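    free monomer + initiator → living end + monomer in chains (k1 = 0.508 M⁻¹ s⁻¹)
    free monomer + living end → monomer in chains + living end, rate k2*[living end]*[free monomer] (k2 = 2.69 M⁻¹ s⁻¹)
    monomer in chains + living end → free monomer + living end, rate k3*[living end] as long as [monomer in chains] is above zero (k3 = 0.323 s⁻¹)
    initiator + monomer in chains → spent initiator (k4 = 0.291 M⁻¹ s⁻¹)
    free monomer → decomposition product (k5 = 4.37 × 10⁻⁶ s⁻¹)

- blue: free monomer 0.80 M; initiator 40 mM; time 15 min
- ochre: free monomer 0.25 M; initiator 40 mM; time 15 min

- which of the two ends with the longer chains by the average number of monomer units in a chain (chains begun, living or dead) ("neither" if they lie within 10%) (blue / ochre / neither)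
- average number of monomer units in a chain (chains begun, living or dead) at the end, blue
- average number of monomer units in a chain (chains begun, living or dead) at the end, ochre

- the average divides the monomer in chains by the number of chains begun, living and dead together
- run time (blue): 15 min

I began with the time of reading, 15 min. If all the initiator became living ends, free monomer would relax by the forward and backward chain steps with a half-life of 6.44 s, far shorter than that time, so I reckoned on those steps balancing. The living end cancels from that balance, which leaves the balance level, the free monomer they leave standing, the ratio of their constants (the equilibrium monomer concentration): 0.120 M.

Length is then a ratio of two amounts, the gap (the charge above the balance level) over the chains begun. With every initiator starting a chain: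

blue: 0.680 M / 40 mM = 17.0
ochre: 0.130 M / 40 mM = 3.25

I computed only the correction, the initiator diverted into spent initiator while monomer in chains grows; each such step also removes one unit of monomer in chains, so it shortens the top of the ratio as well as the bottom. Holding free monomer at its charge gave a diverted fraction of 7.88% in blue, so a length of 18.4, and 17.2% in ochre, so 3.71. That holding suits blue, where the initiator charge is 5.88% of the gap, but not ochre, where it is a third, so for ochre I committed only to the bracket between 3.25 and 3.71.

The forecast gave blue, with 18.4 and 3.55, reasoning that “the monomer in chains is essentially the feed minus 0.12 M”.

The simulation gave blue the longer chains, 18.3 against 3.54.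

At 15.0 min, free monomer stood at 0.120 M in blue and 0.120 M in ochre, both level with the balance level. In blue at that time, the making of monomer in chains over its using up, each step taken net, read 1.00.

For a flask like blue with 0.010 M of initiator, the same gap gives 68.0, and a diverted fraction of 1.97% raises it to 69.3. The computed length there is 69.3.

The numbers were chosen freely; the result is computed.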